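I began from what a flask at one temperature should hold fixed: the ratio of the second step to the first, where starting material and coupling partner give mono adduct, and mono adduct and coupling partner give double product. I took each step to use one partner, so c(coupling partner) cancels from that ratio. The share of mono adduct should then follow conversion, whatever the clock says.

| flask | starting material | coupling partner | temperature | remark | time |
|---|---|---|---|---|---|
| delta | 0.067 M | 0.12 M | −10 °C | run made earlier |  |
| beta | 0.15 M | 0.12 M | 23 °C | run made earlier |  |
| west | 0.10 M | 0.120 M | 5 °C |  | 15 min |
| south-west | 0.10 M | 0.120 M | 35 °C |  | 15 min |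
| east | 0.10 M | 0.120 M | −25 °C |  | 15 min |

| run | time / min | mono adduct / % | double product / % |
|---|---|---|---|
| delta | 2.00 | 12.0 | 3.1 |
| delta | 5.00 | 19.2 | 10.6 |
| delta | 8.00 | 20.3 | 19.6 |
| delta | 12.0 | 18.6 | 29.4 |
| delta | 20.0 | 15.0 | 41.8 |
| delta | 25.0 | 13.1 | 48.5 |
| delta | 30.0 | 11.2 | 52.7 |
| beta | 0.833 | 15.6 | 10.8 |
| beta | 1.50 | 12.7 | 17.7 |
| beta | 2.50 | 9.1 | 21.6 |
| beta | 3.00 | 7.3 | 22.4 |
| beta | 4.00 | 4.4 | 23.1 |
| beta | 5.00 | 2.8 | 23.9 |
| beta | 6.00 | 1.4 | 23.5 |

(standard deviation of a reading: 0.5 percentage points)

* the flask with the highest share of mono adduct in all that became mono adduct or double product or side product A or side product B ("all alike" if they lie within 1.5 percentage points) (west / south-west / east / all alike)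
* share of mono adduct in all that became mono adduct or double product or side product A or side product B, west
* share of mono adduct in all that became mono adduct or double product or side product A or side product B, south-west
* share of mono adduct in all that became mono adduct or double product or side product A or side product B, east

- in percentages every species weighs as the starting material in it: one side product B counts as two
- the numbers in the tables scatter by 0.5 percentage points (one standard deviation)

Let a, m and d be c(starting material), c(mono adduct) and c(double product) as fractions of the starting material charged. Equal steps are the zero of the scale: m would then peak at 36.8%. The delta run's highest reading was lower, 20.3% at 8.00 min, so I read the second step as the faster. Early on, d is about κ(m+d)²/2, so the first delta reading puts the selectivity factor κ, the second rate constant over the first, at 2.72, a figure that carries the scatter of that reading. The curve is then m = (a − a^κ)/(κ − 1).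

Now the settings, by hand. Temperature: the first beta reading, from a run both warmer and richer in starting material, gives 3.10, close to delta, so I expected warming to change speed more than κ. Yet from 3.00 min to 6.00 min in beta, mono adduct fell 5.9 percentage points while double product gained 1.1 points, so I expected warm flasks to sit below the curve. Time and partner: by this reckoning each moves a flask along the curve, where the share at half conversion is 40.5%. So I committed to east, the coldest flask, as highest.

The forecast said east, with 14% for west, 0.1% for south-west and 41% for east, where "conversion is only about 45%". My curve gives about that share at half conversion, not at the conversion the forecast names.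

The flasks gave 9.58% in west, 0.151% in south-west and 65.3% in east, so east stood highest.

    starting material + coupling partner → mono adduct + by-product (k = 0.170 L mol⁻¹ s⁻¹, Ea = 41.0 kJ mol⁻¹)
    coupling partner + mono adduct → double product + by-product (k = 0.480 L mol⁻¹ s⁻¹, Ea = 42.0 kJ mol⁻¹)
    mono adduct + by-product → side product A (k = 0.370 L mol⁻¹ s⁻¹, Ea = 65.0 kJ mol⁻¹)
    starting material + mono adduct → side product B (k = 0.0430 L mol⁻¹ s⁻¹, Ea = 61.0 kJ mol⁻¹)
    (constants at 35 °C)

East had converted 27.7%, against the forecast's 45%, and from its 72.3% of starting material the curve gives 18.0% of mono adduct, against 18.1% in the flask. In west, from 31.6% of starting material, the curve gives 15.8%, but 6.55% stood there. The half-life of mono adduct by the path to side product A in west was 11 min at 2.35 min, shorter than the 15 min of the run, and side product A reached 17.9%.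

The earlier runs and the new flask were computed for an exercise; the scatter is artificial.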